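**Retrosynthetic overview**
1. Locants follow caryophyllane numbering. C1 and C9 are the two cyclobutane CH shared with the nine-membered ring, C11 is CMe2, C4 is the O-bearing quaternary carbon, C5 is the dihydropyran CH, and C8 carries the exocyclic CH2.
2. Last disconnection: the nine-membered carbocycle is cut at C8–C9 and H is removed from C1. This is a syn hydroalkenylation of a C1=C9 cyclobutene by a 2-triflyloxy-1-alkene at the end of the C5 side chain.
3. Enabling feature: C9 is a cyclobutane CH bound to the sp2 carbon C8, and its C8 bond lies trans to the C1–C2 bond. The four-membered ring can therefore be carried as an achiral, strained 1-alkyl-4,4-dimethylcyclobutene, and one operation delivers C1, C9, the trans fusion, the ring and the intact C8=CH2.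
4. Dihydropyran: C4–O and C5 come from a Sharpless epoxide of an E-allylic alcohol opened anti at C5. The CH2 bridge comes from a reductive Knoevenagel coupling with the dearomatised acylphloroglucinol, and cyclodehydration closes the O–C(sp2) bond.
5. Ring order: four-membered ring (purchased) and six-membered trione ring (step 9), then the dihydropyran (step 11), then the nine-membered ring (step 13).

Key step: step 13

Remark: whichever antipode of DTBM-SEGPHOS directs hydride to the C1 face giving (1R,9S) is used.
Remark: 2,2-dimethylcyclobutan-1-one is taken as a catalogue building block.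

Step 1
Reactants: 1 2,2-dimethylcyclobutan-1-one
Product: 2 4,4-dimethylcyclobut-1-en-1-yl trifluoromethanesulfonate
Conditions: LiN(iPr)2, THF, −78 °C; PhNTf2, −78→0 °C
Reagents that add atoms: N-phenylbis(trifluoromethanesulfonimide), O=S(=O)(N(c1ccccc1)S(=O)(=O)C(F)(F)F)C(F)(F)F
Why: Enol triflate formation: deprotonation is possible only at the CH2 flank because the other alpha carbon is quaternary, so O-sulfonylation should fix the double bond regiospecifically between the future C1 and C9.

Step 2
Reactants: 2 4,4-dimethylcyclobut-1-en-1-yl trifluoromethanesulfonate; 3 (4-bromobut-1-yn-1-yl)trimethylsilane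
Product: 5 [4-(4,4-dimethylcyclobut-1-en-1-yl)but-1-yn-1-yl]trimethylsilane, via silylbutynyl Grignard reagent 4 (not isolated)
Conditions: 3, Mg, THF; then 2, Fe(acac)3 (cat.), THF/NMP, −30→0 °C
Reagents that add atoms: none
Why: Iron-catalysed Kumada-type cross-coupling of an alkyl Grignard reagent with an enol triflate should form C1–C2 faster than beta-hydride loss, and the silyl group keeps the alkyne terminus unreactive.

Step 3
Reactants: 5 [4-(4,4-dimethylcyclobut-1-en-1-yl)but-1-yn-1-yl]trimethylsilane
Product: 6 1-(but-3-yn-1-yl)-4,4-dimethylcyclobut-1-ene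
Conditions: K2CO3 (cat.), MeOH, 23 °C
Reagents that add atoms: none
Why: Carbonate-catalysed methanolysis of the alkynyl C–Si bond (protodesilylation) leaves the cyclobutene untouched.

Step 4
Reactants: 6 1-(but-3-yn-1-yl)-4,4-dimethylcyclobut-1-ene
Product: 8 (2E)-5-(4,4-dimethylcyclobut-1-en-1-yl)-3-methylpent-2-en-1-ol, via alkenylalane 7 (not isolated)
Conditions: AlMe3, Cp2ZrCl2 (cat.), CH2Cl2, 0→23 °C; then (CH2O)n, THF, 0→23 °C
Reagents that add atoms: trimethylaluminium, C[Al](C)C; paraformaldehyde (as formaldehyde), C=O
Why: Negishi zirconium-catalysed carboalumination adds methyl and aluminium syn across the terminal alkyne with methyl on the internal carbon, and hydroxymethylation of the alkenylalane with retention should give the E-trisubstituted allylic alcohol needed for the C4/C5 relationship.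

Step 5
Reactants: 8 (2E)-5-(4,4-dimethylcyclobut-1-en-1-yl)-3-methylpent-2-en-1-ol
Product: 9 {(2S,3S)-3-[2-(4,4-dimethylcyclobut-1-en-1-yl)ethyl]-3-methyloxiran-2-yl}methanol
Conditions: Ti(OiPr)4 (cat.), L-(+)-diethyl tartrate (cat.), t-BuOOH, 4 Å MS, CH2Cl2, −20 °C
Reagents that add atoms: tert-butyl hydroperoxide, CC(C)(C)OO
Why: Sharpless asymmetric epoxidation: only the titanium-bound allylic alkene is oxidised, and L-(+)-diethyl tartrate directs oxygen to the face that gives the (2S,3S)-epoxide, which sets C4 as S for the rest of the route.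

Step 6
Reactants: 9 {(2S,3S)-3-[2-(4,4-dimethylcyclobut-1-en-1-yl)ethyl]-3-methyloxiran-2-yl}methanol; 10 2-(2-bromoethyl)-2-methyl-1,3-dioxolane
Product: 12 (2R,3S)-5-(4,4-dimethylcyclobut-1-en-1-yl)-3-methyl-2-[2-(2-methyl-1,3-dioxolan-2-yl)ethyl]pentane-1,3-diol, via dioxolanylethyl Grignard reagent 11 (not isolated)
Conditions: 10, Mg, THF; then CuI (cat.), 9, THF, −30→0 °C
Reagents that add atoms: none
Why: Copper-catalysed Grignard opening of the 2,3-epoxy alcohol is an SN2 attack at the less hindered secondary carbon C5, whose inversion gives 5R while the C4–O bond and 4S are retained (net anti addition of O and C6 across the E-alkene).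

Step 7
Reactants: 12 (2R,3S)-diol
Product: 13 (2R,3S)-bis(triethylsilyl) ether of 12
Conditions: Et3SiOTf, 2,6-lutidine, CH2Cl2, −78→0 °C
Reagents that add atoms: triethylsilyl trifluoromethanesulfonate, CC[Si](CC)(CC)OS(=O)(=O)C(F)(F)F
Why: Silyl triflate silylation covers the primary and the hindered tertiary hydroxyl, which blocks retro-aldol cleavage and beta-elimination at the aldehyde stage, and the ketal tolerates this reagent pair.

Step 8
Reactants: 13 (2R,3S)-bis(triethylsilyl) ether
Product: 14 (2S,3S)-5-(4,4-dimethylcyclobut-1-en-1-yl)-3-methyl-2-[2-(2-methyl-1,3-dioxolan-2-yl)ethyl]-3-(triethylsilyloxy)pentanal (same spatial arrangement as 13; the descriptor at C2 changes with the priorities)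
Conditions: (COCl)2, DMSO, CH2Cl2, −78→−40 °C; Et3N
Reagents that add atoms: none
Why: Swern conditions oxidise a primary triethylsilyl ether directly to the aldehyde while the tertiary silyl ether stays, and the low temperature keeps the alpha stereocentre C5 intact.

Step 9
Reactants: 15 2-methyl-1-(2,4,6-trihydroxyphenyl)propan-1-one (phlorisobutyrophenone)
Product: 16 3,5-dihydroxy-6,6-dimethyl-2-(2-methylpropanoyl)cyclohexa-2,4-dien-1-one (isobutyrylfilicinic acid, enol form of the 4,4-dimethyl-1,3,5-trione)
Conditions: MeI, NaOMe, MeOH, 0→23 °C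
Reagents that add atoms: iodomethane, CI
Why: Dearomative double C-methylation of the acylphloroglucinol: the carbon methylated first becomes the most nucleophilic ring position, so the second methyl should enter at the same carbon and give the gem-dimethyl trione with one free ring CH.

Step 10
Reactants: 14 (2S,3S)-aldehyde; 16 isobutyrylfilicinic acid
Product: 18 trione 16 carrying on its free ring carbon the (2R,3S)-5-(4,4-dimethylcyclobut-1-en-1-yl)-3-methyl-2-[2-(2-methyl-1,3-dioxolan-2-yl)ethyl]-3-(triethylsilyloxy)pentyl group, via alkylidene trione 17 (not isolated)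
Conditions: Hantzsch ester, L-proline (cat.), CH2Cl2, 23 °C
Reagents that add atoms: none
Why: Three-component reductive Knoevenagel alkylation: the acidic ring CH condenses with the aldehyde and the electron-poor alkylidene is reduced at once by hydride transfer from the Hantzsch ester, which forms the CH2 bridge by exclusive C-alkylation without touching C5.

Step 11
Reactants: 18 C-alkylated trione
Product: 20 (2S,3R)-2-[2-(4,4-dimethylcyclobut-1-en-1-yl)ethyl]-5-hydroxy-2,8,8-trimethyl-6-(2-methylpropanoyl)-3-(3-oxobutyl)-3,4-dihydro-2H-chromen-7(8H)-one, via hydroxy ketone 19 (not isolated)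
Conditions: aq HCl (1 M), THF, 23 °C; then PPTS (cat.), PhMe, 60 °C
Reagents that add atoms: water, O
Why: Acid hydrolysis frees the tertiary alcohol and the methyl ketone, and reversible hemiketalisation/dehydration onto the ring carbonyl next to CMe2 should give the vinylogous ester as thermodynamic sink (the hydrogen-bonded enol–isobutyryl chelate stays intact), with retention at C4 because the C4–O bond is never broken.

Step 12
Reactants: 20 dihydropyran methyl ketone
Product: 21 (2S,3R)-enol triflate: as 20, with 3-[3-(trifluoromethylsulfonyloxy)but-3-en-1-yl] in place of 3-(3-oxobutyl)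
Conditions: KN(SiMe3)2 (2.2 equiv), THF, −78 °C; N-(5-chloropyridin-2-yl)bis(trifluoromethanesulfonimide), −78 °C
Reagents that add atoms: N-(5-chloropyridin-2-yl)bis(trifluoromethanesulfonimide), FC(F)(F)S(=O)(=O)N(c1ccc(Cl)cn1)S(=O)(=O)C(F)(F)F
Why: Kinetic deprotonation at the methyl group of the ketone (the first equivalent of base parks the trione as its unreactive enolate) and O-sulfonylation at low temperature should give the terminal enol triflate, that is C8 with its future exocyclic CH2 in place.

Step 13
Reactants: 21 (2S,3R)-enol triflate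
Product: 22 target CNP0497637.1, (1R,4S,5R,9S) in caryophyllane locants
Conditions: Cu(OAc)2 (cat.), DTBM-SEGPHOS (its enantiomer chosen for 22), Pd(OAc)2 (cat.), BrettPhos, MeSiH(OMe)2, NaOSiMe3, THF, 40 °C, slow addition, 2 mM
Reagents that add atoms: none
Why: Proposed new method: ligated copper hydride (monovalent copper, generated from Cu(OAc)2 and the silane) should add syn across the strained trisubstituted C1=C9 bond with H to the substituted C1 and Cu to C9, zerovalent palladium inserts into the C8–O bond of the enol triflate, and stereoretentive copper-to-palladium transfer of the cyclobutyl group followed by reductive elimination forms C8–C9. The closest known reaction types are the intermolecular dual copper hydride/palladium hydroalkenylation of olefins with enol sulfonates and the copper hydride hydrofunctionalisation of 1-substituted cyclobutenes, which are merged here and used for the first time for a medium-ring closure. Only the nine-membered carbocycle is closed, by C(sp3)–C(sp2) reductive elimination from a ten-membered palladacycle, all other rings being already in place. C1 and C9 are set together: the trans ring fusion follows from syn H/Cu addition plus retention (H on C1 and C8 on C9 end up cis, hence the C1–C2 and C9–C8 ring bonds trans), and the absolute sense (1R,9S) follows from the facial choice imposed by the bulky chiral bisphosphine on copper, C4 and C5 being too remote to override it. A competing carbopalladation of the cyclobutene with hydride capture (reductive Heck pathway) would lead to the same constitution and the same relative configuration, so both manifolds converge on 22. The step needs hydrometalation of the cyclobutene only (secured by its ring strain, by the trione being parked as sodium enolate and by the tetrasubstituted push-pull C=C of the vinylogous ester), no beta-hydride loss (it would have to regenerate a cyclobutene) and ring closure over oligomerisation (secured by slow addition at high dilution and by the gauche, trans-diequatorial placement of the two arms on C4 and C5).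

**Compound list**
1 | 2,2-dimethylcyclobutan-1-one | CC1(C)CCC1=O | starting material
2 | 4,4-dimethylcyclobut-1-en-1-yl trifluoromethanesulfonate | CC1(C)CC=C1OS(=O)(=O)C(F)(F)F | intermediate
3 | (4-bromobut-1-yn-1-yl)trimethylsilane | C[Si](C)(C)C#CCCBr | starting material
4 | [4-(trimethylsilyl)but-3-yn-1-yl]magnesium bromide | C[Si](C)(C)C#CCC[Mg]Br | intermediate
5 | [4-(4,4-dimethylcyclobut-1-en-1-yl)but-1-yn-1-yl]trimethylsilane | CC1(C)CC=C1CCC#C[Si](C)(C)C | intermediate
6 | 1-(but-3-yn-1-yl)-4,4-dimethylcyclobut-1-ene | CC1(C)CC=C1CCC#C | intermediate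
7 | [(1E)-4-(4,4-dimethylcyclobut-1-en-1-yl)-2-methylbut-1-en-1-yl]dimethylalane | CC1(C)CC=C1CC/C(C)=C/[Al](C)C | intermediate
8 | (2E)-5-(4,4-dimethylcyclobut-1-en-1-yl)-3-methylpent-2-en-1-ol | CC1(C)CC=C1CC/C(C)=C/CO | intermediate
9 | {(2S,3S)-3-[2-(4,4-dimethylcyclobut-1-en-1-yl)ethyl]-3-methyloxiran-2-yl}methanol | OC[C@@H]1O[C@@]1(C)CCC2=CCC2(C)C | intermediate
10 | 2-(2-bromoethyl)-2-methyl-1,3-dioxolane | CC1(CCBr)OCCO1 | starting material
11 | [2-(2-methyl-1,3-dioxolan-2-yl)ethyl]magnesium bromide | CC1(CC[Mg]Br)OCCO1 | intermediate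
12 | (2R,3S)-5-(4,4-dimethylcyclobut-1-en-1-yl)-3-methyl-2-[2-(2-methyl-1,3-dioxolan-2-yl)ethyl]pentane-1,3-diol | CC1(OCCO1)CC[C@@H]([C@@](C)(O)CCC2=CCC2(C)C)CO | intermediate
13 | (2R,3S)-bis(triethylsilyl) ether of 12 | CC1(OCCO1)CC[C@@H]([C@@](C)(O[Si](CC)(CC)CC)CCC2=CCC2(C)C)CO[Si](CC)(CC)CC | intermediate
14 | (2S,3S)-5-(4,4-dimethylcyclobut-1-en-1-yl)-3-methyl-2-[2-(2-methyl-1,3-dioxolan-2-yl)ethyl]-3-(triethylsilyloxy)pentanal | CC1(OCCO1)CC[C@@H]([C@@](C)(O[Si](CC)(CC)CC)CCC2=CCC2(C)C)C=O | intermediate
15 | 2-methyl-1-(2,4,6-trihydroxyphenyl)propan-1-one | CC(C)C(=O)c1c(O)cc(O)cc1O | starting material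
16 | 3,5-dihydroxy-6,6-dimethyl-2-(2-methylpropanoyl)cyclohexa-2,4-dien-1-one | CC(C)C(=O)C1=C(O)C=C(O)C(C)(C)C1=O | intermediate
17 | alkylidene trione (Knoevenagel adduct of 14 and 16, double-bond geometry open) | CC1(OCCO1)CC[C@@H]([C@@](C)(O[Si](CC)(CC)CC)CCC2=CCC2(C)C)C=C3C(=O)C(C)(C)C(=O)C(C(=O)C(C)C)=C3O | intermediate
18 | C-alkylated trione, side chain (2R,3S) | CC1(OCCO1)CC[C@@H]([C@@](C)(O[Si](CC)(CC)CC)CCC2=CCC2(C)C)CC3=C(O)C(C)(C)C(=O)C(C(=O)C(C)C)=C3O | intermediate
19 | hydroxy ketone (18 without silyl group and ketal) | CC(=O)CC[C@@H]([C@@](C)(O)CCC1=CCC1(C)C)CC2=C(O)C(C)(C)C(=O)C(C(=O)C(C)C)=C2O | intermediate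
20 | (2S,3R)-2-[2-(4,4-dimethylcyclobut-1-en-1-yl)ethyl]-5-hydroxy-2,8,8-trimethyl-6-(2-methylpropanoyl)-3-(3-oxobutyl)-3,4-dihydro-2H-chromen-7(8H)-one | CC(=O)CC[C@@H]1CC2=C(O[C@@]1(C)CCC3=CCC3(C)C)C(C)(C)C(=O)C(C(=O)C(C)C)=C2O | intermediate
21 | (2S,3R)-enol triflate of 20 (3-[3-(trifluoromethylsulfonyloxy)but-3-en-1-yl]) | C=C(OS(=O)(=O)C(F)(F)F)CC[C@@H]1CC2=C(O[C@@]1(C)CCC3=CCC3(C)C)C(C)(C)C(=O)C(C(=O)C(C)C)=C2O | intermediate
22 | CNP0497637.1, (1R,4S,5R,9S) | C=C1CC[C@@H]2CC3=C(O[C@@]2(C)CC[C@@H]2[C@@H]1CC2(C)C)C(C)(C)C(=O)C(C(=O)C(C)C)=C3O | target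

**Step count.** Total: 13 steps. Longest linear sequence: 12 steps (steps 1–8 and 10–13).

**Steps most likely to fail**

Step 13. Intermolecular coupling may outrun ring closure. The cyclobutylcopper species may be protonated before it reaches palladium, which would simply reduce the cyclobutene. Configuration may also erode during the metal-to-metal transfer. The fallback uses known reactions and makes the nucleophile stoichiometric, so that every molecule carries it. It sets out from 21. Copper-catalysed asymmetric hydroboration of the cyclobutene with pinacolborane (CuCl, the DTBM-SEGPHOS enantiomer that delivers F1, KOtBu, THF) should give, by syn addition, the trans cyclobutyl pinacol boronate F1. KHF2 in aqueous methanol converts it into the potassium cyclobutyltrifluoroborate F2. An intramolecular Suzuki–Miyaura coupling of the secondary cyclobutyltrifluoroborate with the enol triflate (Pd(OAc)2, di(1-adamantyl)-n-butylphosphine, Cs2CO3, toluene/water, high dilution) then comes back to the route at 22.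

Step 10. Condensation of the hindered alpha-branched aldehyde may be slow. This would leave time for enolisation (epimerisation at C5) or for loss of silanolate from the alkylidene before hydride transfer. The fallback separates trapping from reduction. It sets out from 14 and 16. A three-component condensation with thiophenol (piperidine cat., CH2Cl2) captures the alkylidene as it forms, giving the phenylsulfanyl adduct F3. Radical desulfurisation (Bu3SnH, AIBN, PhMe, 80 °C) comes back to the route at 18.

Step 12. The trione enolate may be O-sulfonylated in competition. The ketone enolate may also equilibrate to the internal isomer while two anionic sites coexist. The fallback removes the acidic site first. It sets out from 20. Silylation of the enol (t-BuMe2SiCl, imidazole, DMF) gives the enol silyl ether F4. One equivalent of KN(SiMe3)2 and the same triflating reagent at −78 °C give the silylated enol triflate F5. Brief treatment with aqueous acetic acid in THF comes back to the route at 21.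

**Further compounds**
F1 | step 13 | trans cyclobutyl pinacol boronate of 21 (B on C9, H on C1, syn) | C=C(OS(=O)(=O)C(F)(F)F)CC[C@@H]1CC2=C(O[C@@]1(C)CC[C@@H]3[C@@H](B4OC(C)(C)C(C)(C)O4)CC3(C)C)C(C)(C)C(=O)C(C(=O)C(C)C)=C2O
F2 | step 13 | potassium cyclobutyltrifluoroborate from F1 | C=C(OS(=O)(=O)C(F)(F)F)CC[C@@H]1CC2=C(O[C@@]1(C)CC[C@@H]3[C@@H]([B-](F)(F)F)CC3(C)C)C(C)(C)C(=O)C(C(=O)C(C)C)=C2O.[K+]
F3 | step 10 | phenylsulfanyl adduct of 14, 16 and thiophenol (configuration at the S-bearing carbon open) | CC1(OCCO1)CC[C@@H]([C@@](C)(O[Si](CC)(CC)CC)CCC2=CCC2(C)C)C(Sc3ccccc3)C4=C(O)C(C)(C)C(=O)C(C(=O)C(C)C)=C4O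
F4 | step 12 | tert-butyldimethylsilyl enol ether of 20 | CC(=O)CC[C@@H]1CC2=C(O[C@@]1(C)CCC3=CCC3(C)C)C(C)(C)C(=O)C(C(=O)C(C)C)=C2O[Si](C)(C)C(C)(C)C
F5 | step 12 | tert-butyldimethylsilyl enol ether of 21 | C=C(OS(=O)(=O)C(F)(F)F)CC[C@@H]1CC2=C(O[C@@]1(C)CCC3=CCC3(C)C)C(C)(C)C(=O)C(C(=O)C(C)C)=C2O[Si](C)(C)C(C)(C)C
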